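**Retrosynthetic overview**

1. The target is a trans-3,4-dibenzyl-γ-butyrolactone, and the last two operations only unmask methylene groups: Raney nickel deletes a 1,3-dithiane at the C4 benzylic carbon, and before that a C5 menthyl acetal (a C5–O bond absent from the target) is reduced to the C5 CH2.
2. Key disconnection: the bond from the 3,4-dimethoxybenzyl CH2 to lactone C3. It is made by SN2 benzylation of a lactone enolate generated in the same flask by Michael addition of a lithiated 2-(3,4,5-trimethoxyphenyl)-1,3-dithiane to C4 of (5R)-5-menthyloxyfuran-2(5H)-one; this three-component coupling also sets C3 and C4.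
3. Enabling feature: in the ring O1–C2(=O)–C3–C4–C5 the two benzyl-bearing, trans-related carbons are C3 (α to the carbonyl C2, a donor) and C4 (β, an acceptor), the two ends of a butenolide C3=C4 bond. C5 is a bare CH2 that can carry a removable alkoxy stereocontrol group, and the benzylic CH2 on C4 can be carried at the dithiane (acyl anion) oxidation level.
4. Ring order: both arenes and the lactone ring are bought; the temporary dithiane ring is formed first and destroyed last; the lactone ring is opened and reclosed once when the auxiliary is removed.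

Key step: step 2

Remark: (5R)-5-[(1R,2S,5R)-menthyloxy]furan-2(5H)-one (the acetal of (−)-menthol) and 3,4-dimethoxybenzyl bromide are taken as catalogue compounds; the bromide is used from a fresh lot because it hydrolyses on storage.

Step 1
Reactants: 1 3,4,5-trimethoxybenzaldehyde; 2 propane-1,3-dithiol
Product: 3 2-(3,4,5-trimethoxyphenyl)-1,3-dithiane
Conditions: BF3·OEt2 (0.2 equiv), CH2Cl2, 0 °C → rt
Reagents that add atoms: none
Why: Lewis-acid-catalysed dithioacetalisation of an aromatic aldehyde; the aryl methyl ethers are inert and no stereocentre is formed.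

Step 2
Reactants: 3 2-(3,4,5-trimethoxyphenyl)-1,3-dithiane; 4 (5R)-5-[(1R,2S,5R)-menthyloxy]furan-2(5H)-one; 5 3,4-dimethoxybenzyl bromide
Product: 8 (3R,4R,5R)-3-(3,4-dimethoxybenzyl)-5-[(1R,2S,5R)-menthyloxy]-4-[2-(3,4,5-trimethoxyphenyl)-1,3-dithian-2-yl]dihydrofuran-2(3H)-one, via lithiated dithiane 6 (not isolated), via lithium lactone enolate 7 (not isolated)
Conditions: n-BuLi (1.0 equiv), THF, −78 → −30 °C; then 4, −78 °C; then 5 (1.3 equiv), DMPU, −78 °C → rt; aq. NH4Cl
Reagents that add atoms: n-butyllithium, [Li]CCCC (its lithium is held only by the intermediates 6 and 7; no atom of it stays in 8)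
Why: n-BuLi removes the C2–H of dithiane 3 to give the sulfur- and aryl-stabilised carbanion 6, which adds in a Michael reaction to C4 of butenolide 4, and the lithium lactone enolate 7 so formed is C-benzylated at C3 by bromide 5 (SN2), which makes the bond between the 3,4-dimethoxybenzyl CH2 and C3 and completes the carbon skeleton in one flask. The closest known reaction type is the tandem conjugate addition–enolate alkylation of lithiated aryl thioacetals (Corey–Seebach umpolung), γ-alkoxybutenolides and benzylic halides. No ring is closed in this step; the lactone ring of 4 is carried through. C4 is controlled by the C5 menthyloxy group of 4, anti to which the carbanion adds, and C3 is controlled by the new bulky dithianyl group at C4, anti to which the bromide approaches the enolate, so the (5R) acetal centre should be relayed into the 3,4-trans (3R,4R,5R) array. The step needs 1,4- over 1,2-addition, which the soft, delocalised aryl dithiane anion and the low temperature secure, and C-monoalkylation, which the lithium enolate, the reactive benzylic bromide with DMPU and the shielding of the remaining C3–H in 8 secure.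

Step 3
Reactants: 8 (3R,4R,5R)-3-(3,4-dimethoxybenzyl)-5-[(1R,2S,5R)-menthyloxy]-4-[2-(3,4,5-trimethoxyphenyl)-1,3-dithian-2-yl]dihydrofuran-2(3H)-one
Product: 11 (3R,4R)-3-(3,4-dimethoxybenzyl)-4-[2-(3,4,5-trimethoxyphenyl)-1,3-dithian-2-yl]dihydrofuran-2(3H)-one, via potassium aldehyde carboxylate 9 (not isolated), via potassium hydroxy carboxylate 10 (not isolated)
Conditions: NaBH4, KOH, EtOH–H2O, 0 °C → rt; then 2 M HCl to pH 1–2, rt
Reagents that add atoms: potassium hydroxide, [K+].[OH-] (potassium and the hydroxide oxygen are found in 9 and 10; in 11 at most one lactone oxygen can stem from it, because relactonisation expels one carboxylate oxygen as water)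
Why: Saponification of the acyl acetal (a masked aldehyde acid) releases menthol and the aldehyde 9, which borohydride should reduce to 10 faster than it enolises, and acidification closes the γ-lactone with C2 still the carbonyl carbon (hydrolysis–reduction–lactonisation of a γ-alkoxy lactone); C3 sits α to a carboxylate and is not epimerised, and the dithiane is inert to hydride, base and dilute acid.

Step 4
Reactants: 11 (3R,4R)-3-(3,4-dimethoxybenzyl)-4-[2-(3,4,5-trimethoxyphenyl)-1,3-dithian-2-yl]dihydrofuran-2(3H)-one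
Product: 12 (3R,4R)-3-(3,4-dimethoxybenzyl)-4-(3,4,5-trimethoxybenzyl)dihydrofuran-2(3H)-one
Conditions: Raney Ni (W-2, excess, washed to neutrality), EtOH, reflux
Reagents that add atoms: none
Why: Mozingo-type hydrogenolysis of the two C–S bonds turns the dithiane carbon into the benzylic CH2; the lactone, the aryl ethers and both stereocentres (neither bonded to sulfur, and trans being the more stable arrangement) should be unaffected.

**Compound list**

1 | 3,4,5-trimethoxybenzaldehyde | COc1cc(C=O)cc(OC)c1OC | starting material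
2 | propane-1,3-dithiol | SCCCS | starting material
3 | 2-(3,4,5-trimethoxyphenyl)-1,3-dithiane | COc1cc(C2SCCCS2)cc(OC)c1OC | intermediate
4 | (5R)-5-[(1R,2S,5R)-menthyloxy]furan-2(5H)-one | O=C1C=C[C@H](O[C@@H]2C[C@H](C)CC[C@H]2C(C)C)O1 | starting material
5 | 3,4-dimethoxybenzyl bromide | COc1ccc(CBr)cc1OC | starting material
6 | 2-lithio-2-(3,4,5-trimethoxyphenyl)-1,3-dithiane (not isolated) | [Li]C1(c2cc(OC)c(OC)c(OC)c2)SCCCS1 | intermediate
7 | lithium (4R,5R)-5-[(1R,2S,5R)-menthyloxy]-4-[2-(3,4,5-trimethoxyphenyl)-1,3-dithian-2-yl]-4,5-dihydrofuran-2-olate (not isolated) | [Li+].[O-]C1=C[C@@H](C2(c3cc(OC)c(OC)c(OC)c3)SCCCS2)[C@H](O[C@@H]2C[C@H](C)CC[C@H]2C(C)C)O1 | intermediate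
8 | (3R,4R,5R)-3-(3,4-dimethoxybenzyl)-5-[(1R,2S,5R)-menthyloxy]-4-[2-(3,4,5-trimethoxyphenyl)-1,3-dithian-2-yl]dihydrofuran-2(3H)-one | O=C1[C@H](Cc2ccc(OC)c(OC)c2)[C@@H](C2(c3cc(OC)c(OC)c(OC)c3)SCCCS2)[C@H](O[C@@H]2C[C@H](C)CC[C@H]2C(C)C)O1 | intermediate
9 | potassium (2R,3R)-2-(3,4-dimethoxybenzyl)-4-oxo-3-[2-(3,4,5-trimethoxyphenyl)-1,3-dithian-2-yl]butanoate (not isolated) | [K+].[O-]C(=O)[C@H](Cc1ccc(OC)c(OC)c1)[C@@H](C1(c2cc(OC)c(OC)c(OC)c2)SCCCS1)C=O | intermediate
10 | potassium (2R,3R)-2-(3,4-dimethoxybenzyl)-4-hydroxy-3-[2-(3,4,5-trimethoxyphenyl)-1,3-dithian-2-yl]butanoate (not isolated) | [K+].[O-]C(=O)[C@H](Cc1ccc(OC)c(OC)c1)[C@@H](C1(c2cc(OC)c(OC)c(OC)c2)SCCCS1)CO | intermediate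
11 | (3R,4R)-3-(3,4-dimethoxybenzyl)-4-[2-(3,4,5-trimethoxyphenyl)-1,3-dithian-2-yl]dihydrofuran-2(3H)-one | O=C1[C@H](Cc2ccc(OC)c(OC)c2)[C@@H](C2(c3cc(OC)c(OC)c(OC)c3)SCCCS2)CO1 | intermediate
12 | (3R,4R)-3-(3,4-dimethoxybenzyl)-4-(3,4,5-trimethoxybenzyl)dihydrofuran-2(3H)-one | COc1ccc(C[C@H]2C(=O)OC[C@@H]2Cc2cc(OC)c(OC)c(OC)c2)cc1OC | target

**Step count**

Total steps: 4. Longest linear sequence: 4 steps (1 → 3 → 8 → 11 → 12).

**Steps most likely to fail**

Step 2. The hindered enolate may be captured incompletely by the benzylic bromide (proton transfer, or loss of the bromide to unreacted carbanion), or the second bond may form with poor facial control. The fallback sets out from 3 and 4 and comes back to the route at 12; it separates the two C–C bond formations and moves the benzylation to the end, onto a small lactone enolate.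
- The carbanion from 3 (n-BuLi, THF, −78 °C) is added to 4 and the enolate is quenched with aq. NH4Cl. This should give the Michael adduct (4R,5R)-5-[(1R,2S,5R)-menthyloxy]-4-[2-(3,4,5-trimethoxyphenyl)-1,3-dithian-2-yl]dihydrofuran-2(3H)-one F1.
- NaBH4/KOH in EtOH–H2O opens it through potassium (3R)-4-oxo-3-[2-(3,4,5-trimethoxyphenyl)-1,3-dithian-2-yl]butanoate F2 and its reduction product potassium (3R)-4-hydroxy-3-[2-(3,4,5-trimethoxyphenyl)-1,3-dithian-2-yl]butanoate F3. Acidification should close (4R)-4-[2-(3,4,5-trimethoxyphenyl)-1,3-dithian-2-yl]dihydrofuran-2(3H)-one F4.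
- Raney nickel in EtOH should then give (4R)-4-(3,4,5-trimethoxybenzyl)dihydrofuran-2(3H)-one F5.
- LDA in THF at −78 °C gives lithium (4R)-4-(3,4,5-trimethoxybenzyl)-4,5-dihydrofuran-2-olate F6. Its alkylation with 5 anti to the C4 benzyl group (the classical trans-selective α-benzylation of β-benzyl-γ-butyrolactones) should give 12 directly.

Step 3. The ring-opened aldehyde may enolise in the alkaline medium before hydride delivery, which would erode the C4 configuration, or relactonisation may be incomplete. The fallback sets out from 8 and comes back at 11; the acetal is cleaved in acid and the reduction is done separately, so that no hydroxide is present while the aldehyde exists.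
- Hydrolysis of 8 in TFA–H2O–THF at 40 °C (water-rich, so that water and not an arene captures the C5 cation) should give menthol and the lactol (3R,4R)-3-(3,4-dimethoxybenzyl)-5-hydroxy-4-[2-(3,4,5-trimethoxyphenyl)-1,3-dithian-2-yl]dihydrofuran-2(3H)-one F7 (C5 epimers).
- NaBH4 in EtOH at 0 °C reduces the open form of this pseudo-acid, sodium (2R,3R)-2-(3,4-dimethoxybenzyl)-4-oxo-3-[2-(3,4,5-trimethoxyphenyl)-1,3-dithian-2-yl]butanoate F8, to sodium (2R,3R)-2-(3,4-dimethoxybenzyl)-4-hydroxy-3-[2-(3,4,5-trimethoxyphenyl)-1,3-dithian-2-yl]butanoate F9.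
- Acidification should close 11.

Step 4. The C–S hydrogenolysis may stop short, or material may be lost by adsorption on the large excess of nickel. The fallback sets out from 11 and comes back at 12; sulfur is removed by oxidative hydrolysis and the resulting benzylic carbonyl is taken out by hydrogenolysis.
- PhI(OCOCF3)2 in MeCN–H2O at 0 °C should convert 11 into the aryl ketone (3R,4R)-3-(3,4-dimethoxybenzyl)-4-(3,4,5-trimethoxybenzoyl)dihydrofuran-2(3H)-one F10.
- H2, Pd/C in AcOH with a trace of HClO4 should reduce the electron-rich aryl ketone through the benzylic alcohol (3R,4R)-3-(3,4-dimethoxybenzyl)-4-[hydroxy(3,4,5-trimethoxyphenyl)methyl]dihydrofuran-2(3H)-one F11 (carbinol epimers) to 12.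
- The 3,4-trans arrangement is the more stable one, so enolisation of the ketone at C4 should not cost configuration.

**Further compounds**

F1 | step 2 | (4R,5R)-5-[(1R,2S,5R)-menthyloxy]-4-[2-(3,4,5-trimethoxyphenyl)-1,3-dithian-2-yl]dihydrofuran-2(3H)-one | O=C1C[C@@H](C2(c3cc(OC)c(OC)c(OC)c3)SCCCS2)[C@H](O[C@@H]2C[C@H](C)CC[C@H]2C(C)C)O1
F2 | step 2 | potassium (3R)-4-oxo-3-[2-(3,4,5-trimethoxyphenyl)-1,3-dithian-2-yl]butanoate | [K+].[O-]C(=O)C[C@@H](C1(c2cc(OC)c(OC)c(OC)c2)SCCCS1)C=O
F3 | step 2 | potassium (3R)-4-hydroxy-3-[2-(3,4,5-trimethoxyphenyl)-1,3-dithian-2-yl]butanoate | [K+].[O-]C(=O)C[C@@H](C1(c2cc(OC)c(OC)c(OC)c2)SCCCS1)CO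
F4 | step 2 | (4R)-4-[2-(3,4,5-trimethoxyphenyl)-1,3-dithian-2-yl]dihydrofuran-2(3H)-one | O=C1C[C@@H](C2(c3cc(OC)c(OC)c(OC)c3)SCCCS2)CO1
F5 | step 2 | (4R)-4-(3,4,5-trimethoxybenzyl)dihydrofuran-2(3H)-one | O=C1C[C@@H](Cc2cc(OC)c(OC)c(OC)c2)CO1
F6 | step 2 | lithium (4R)-4-(3,4,5-trimethoxybenzyl)-4,5-dihydrofuran-2-olate | [Li+].[O-]C1=C[C@@H](Cc2cc(OC)c(OC)c(OC)c2)CO1
F7 | step 3 | (3R,4R)-3-(3,4-dimethoxybenzyl)-5-hydroxy-4-[2-(3,4,5-trimethoxyphenyl)-1,3-dithian-2-yl]dihydrofuran-2(3H)-one (C5 epimers) | O=C1[C@H](Cc2ccc(OC)c(OC)c2)[C@@H](C2(c3cc(OC)c(OC)c(OC)c3)SCCCS2)C(O)O1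
F8 | step 3 | sodium (2R,3R)-2-(3,4-dimethoxybenzyl)-4-oxo-3-[2-(3,4,5-trimethoxyphenyl)-1,3-dithian-2-yl]butanoate | [Na+].[O-]C(=O)[C@H](Cc1ccc(OC)c(OC)c1)[C@@H](C1(c2cc(OC)c(OC)c(OC)c2)SCCCS1)C=O
F9 | step 3 | sodium (2R,3R)-2-(3,4-dimethoxybenzyl)-4-hydroxy-3-[2-(3,4,5-trimethoxyphenyl)-1,3-dithian-2-yl]butanoate | [Na+].[O-]C(=O)[C@H](Cc1ccc(OC)c(OC)c1)[C@@H](C1(c2cc(OC)c(OC)c(OC)c2)SCCCS1)CO
F10 | step 4 | (3R,4R)-3-(3,4-dimethoxybenzyl)-4-(3,4,5-trimethoxybenzoyl)dihydrofuran-2(3H)-one | O=C1[C@H](Cc2ccc(OC)c(OC)c2)[C@@H](C(=O)c2cc(OC)c(OC)c(OC)c2)CO1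
F11 | step 4 | (3R,4R)-3-(3,4-dimethoxybenzyl)-4-[hydroxy(3,4,5-trimethoxyphenyl)methyl]dihydrofuran-2(3H)-one (carbinol epimers) | O=C1[C@H](Cc2ccc(OC)c(OC)c2)[C@@H](C(O)c2cc(OC)c(OC)c(OC)c2)CO1
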